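The data are calculated with made-up constants; the scatter is artificial.

Watch the partner: its charge R, held against one concentration H, sets the order of the starting rate. Sunday's and Monday's flasks differ in partner charge, so their rates give H.

| setting | Sunday's | Monday's | Friday's |
|---|---|---|---|
| starting material | 50.0 mM | 50.0 mM | 120 mM |
| partner | 50.0 mM | 150 mM | 50.0 mM |
| catalyst | 4.00 mM | 4.00 mM | 4.00 mM |
| time |  |  | 28 min |

| run | time / min | [product] / mM |
|---|---|---|
| Sunday's run | 3.5 | 5.2 |
| Sunday's run | 7.0 | 9.4 |
| Sunday's run | 10 | 13.4 |
| Sunday's run | 14 | 18.5 |
| Sunday's run | 18 | 23.0 |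
| Sunday's run | 21 | 25.6 |
| Sunday's run | 24 | 28.4 |
| Sunday's run | 28 | 31.9 |
| Monday's run | 3.5 | 3.0 |
| Monday's run | 7.0 | 5.1 |
| Monday's run | 10 | 7.5 |
| Monday's run | 14 | 10.4 |
| Monday's run | 18 | 12.3 |
| Monday's run | 21 | 15.7 |
| Monday's run | 24 | 16.6 |
| Monday's run | 28 | 19.1 |

(readings scatter by 0.4 mM)

1. apparent order in [partner] of the starting rate, round the charge of the Sunday's run (the rate where two percent of its starting material have turned into product)
2. product in the Friday's run at 28 min, as a share of the starting material charged

- Overall: starting material + partner -> product, with catalyst as catalyst.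
- Constant volume, constant temperature.
- Readings of a species count what is bound in complexes too.
- "The second partner" is partner.
- An order is taken over about fifteen percent of the charge, up and down.

At 10 min, Sunday's flask reads 13.4 mM of product and Monday's flask reads 7.5 mM, so Monday's flask has made less, and the ratio ρ of these readings is 0.560. We assume that the rate falls with 1/(1 + R/H) and let ρ stand for the ratio of the starting rates. With R′ for Monday's partner charge, our reckoning gives

H = (ρR′ − R)/(1 − ρ) = 77.1 mM

This H is the partner concentration where the order in partner stands midway between zero and minus one. For Sunday's flask we then expect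

n = −R/(R + H) = −0.393

Friday's flask has Sunday's partner charge but more starting material, so the partner is the limiting reagent and the ceiling is R/S = 41.7 %. We assume first order in starting material, and Sunday's mean rate r up to 10 min, 1.34 mM min⁻¹, gives the constant

k = r(1 + R/H)/S = 0.0442 min⁻¹

Integrating with Friday's S, the ceiling comes at

t = [R/H + ((H + R − S)/H) ln(S/(S − R))]/k = 15.8 min

That is earlier than the 28 min asked, so we commit to the ceiling.

The forecast gives −0.45 for the order, on the ground that “The partner therefore inhibits”, and 38 % for Friday's flask; both numbers differ from ours.

The flask gives an order of −0.37 in Sunday's flask and 41.7 % in Friday's flask.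

    catalyst + starting material → catalyst-substrate complex (20.70 M⁻¹ min⁻¹)
    catalyst-substrate complex + partner → product + catalyst (273.0 M⁻¹ min⁻¹)
    2 starting material ⇌ idle substrate dimer, settled at all times (11.40 M⁻¹)
    catalyst + partner ⇌ idle catalyst-reagent complex, settled at all times (14.50 M⁻¹)

In Sunday's flask, R/(R + H) reads 0.393. The partner slows that flask because it pairs with catalyst as the idle catalyst-reagent complex. Without this pairing, the order in Sunday's flask moves from −0.37 to 0.056, a shift of 0.43.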